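**Plan**
The chain is numbered C1 (ester carbonyl) to C23. The retrosynthesis cuts C4=C5 and C8=C9 by phosphonate olefinations (the first cut releases the cyclohexyl ester as a phosphonocrotonate), then cuts C14–C15 and C15–C16 together.
The enabling feature is that the C15 carbinol lies between the C14 carbinol and the C16 methylene, with O17 one carbon further. C15 can therefore be a silyl-dithiane carbanion that opens a C16–C17 epoxide, passes its silicon to O17, and then attacks a C14 aldehyde. No ring forms; the only ring (the cyclohexane) comes intact from shikimic acid.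
Forward: the C16–C23 chloro epoxide and the C9–C14 aldehyde are made separately and joined at C15 in one flask. The C15 ketone is unmasked and reduced, and the polyene is grown C9 → C5 → C1, the last olefination bringing the ring ester; deallylation and desilylation finish.
Stereochemistry: C18 from D-serine; C19 and C17 by Cornforth additions to α-chloro aldehydes; C12/C13 from Sharpless epoxidation and invertive alkynylalane opening; C14 by Felkin–Anh addition; C15 by chelate-controlled reduction.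
Ring C3′/C4′ come from shikimic acid and C1′ from hydroxyl-directed hydrogenation; 20E from hydrozirconation, 10Z from trans-hydrostannation/chlorodestannation, 2E,4E,6E,8E from the olefinations.

Key step: step 27

Assumption: 4-methoxybenzyl propargyl ether (17), ethyl (E)-4-bromo-2-methylbut-2-enoate (39) and 2-(tert-butyldimethylsilyl)-1,3-dithiane (41) are taken as purchasable; each is otherwise one step from propargyl alcohol, ethyl tiglate or 1,3-dithiane.
Conventions: TBS = tert-butyldimethylsilyl, TES = triethylsilyl, PMB = 4-methoxybenzyl; chain locants C1–C23 follow the target, ring locants are C1′ (carboxyl), C3′ (acyloxy), C4′ (hydroxyl).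

**Part A – C16–C23 chloro epoxide**

Step 1
Reactants: 1 D-serine
Product: 2 (R)-2-chloro-3-hydroxypropanoic acid
Conditions: NaNO2, 6 M HCl, 0 °C → rt
Reagents that add atoms: hydrogen chloride, Cl
Why: Deaminative chlorination by diazotisation in hydrochloric acid replaces nitrogen by chloride with net retention through an α-lactone (double inversion), so D-serine gives the R chloride that becomes C18.

Step 2
Reactants: 2 (R)-2-chloro-3-hydroxypropanoic acid
Product: 3 methyl (R)-2-chloro-3-hydroxypropanoate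
Conditions: MeOH, AcCl (cat.), 0 °C → rt
Reagents that add atoms: methanol, CO
Why: Fischer esterification under anhydrous HCl leaves the chlorohydrin and its stereocentre untouched.

Step 3
Reactants: 3 methyl (R)-2-chloro-3-hydroxypropanoate
Product: 4 methyl (R)-2-chloro-3-(triethylsilyloxy)propanoate
Conditions: Et3SiCl, imidazole, CH2Cl2, 0 °C
Reagents that add atoms: chlorotriethylsilane, CC[Si](Cl)(CC)CC
Why: Silylation of the primary alcohol with chlorosilane and imidazole is much faster than base-induced closure of the chlorohydrin, and the TES ether can later be removed beside a secondary TBS ether.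

Step 4
Reactants: 4 methyl (R)-2-chloro-3-(triethylsilyloxy)propanoate
Product: 5 (R)-2-chloro-3-(triethylsilyloxy)propanal
Conditions: i-Bu2AlH, CH2Cl2, −78 °C; aq potassium sodium tartrate
Reagents that add atoms: none
Why: Partial reduction of the ester stops at the aluminium hemiacetal, which the α-chlorine stabilises at −78 °C, so the sensitive α-chloro aldehyde appears only on cold work-up and is used at once.

Step 5
Reactants: 5 (R)-2-chloro-3-(triethylsilyloxy)propanal; 6 but-1-yne
Product: 9 (2R,3S,4E)-2-chloro-1-(triethylsilyloxy)hept-4-en-3-ol, via (E)-but-1-enylzirconocene chloride 7 (not isolated), via (E)-but-1-enyl(methyl)zinc 8 (not isolated)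
Conditions: 6, Cp2Zr(H)Cl, CH2Cl2, rt; Me2Zn, toluene, −65 °C; then 5, −65 → 0 °C; aq NH4Cl
Reagents that add atoms: none
Why: syn-Hydrozirconation of the terminal alkyne fixes the E olefin, zirconium-to-zinc transmetalation gives a weakly basic alkenylzinc, and its addition through the Cornforth transition state (C–Cl antiperiplanar to C=O) should give the 18,19-anti chlorohydrin, setting C19 as S.

Step 6
Reactants: 9 (2R,3S,4E)-2-chloro-1-(triethylsilyloxy)hept-4-en-3-ol
Product: 10 (2R,3S,4E)-3-(TBS-oxy)-2-chloro-1-(TES-oxy)hept-4-ene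
Conditions: TBSOTf, 2,6-lutidine, CH2Cl2, −78 °C
Reagents that add atoms: tert-butyldimethylsilyl triflate, CC(C)(C)[Si](C)(C)OS(=O)(=O)C(F)(F)F
Why: Silyl triflate with 2,6-lutidine silylates the secondary allylic alcohol under conditions too weakly basic to close the chlorohydrin to an epoxide.

Step 7
Reactants: 10 (2R,3S,4E)-3-(TBS-oxy)-2-chloro-1-(TES-oxy)hept-4-ene
Product: 11 (2R,3S,4E)-3-(TBS-oxy)-2-chlorohept-4-en-1-ol
Conditions: PPTS, MeOH/CH2Cl2, 0 °C
Reagents that add atoms: none
Why: Acid-catalysed methanolysis cleaves the primary TES ether far faster than the secondary TBS ether (selective desilylation).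

Step 8
Reactants: 11 (2R,3S,4E)-3-(TBS-oxy)-2-chlorohept-4-en-1-ol
Product: 12 (2S,3S,4E)-3-(TBS-oxy)-2-chlorohept-4-enal
Conditions: Dess–Martin periodinane, NaHCO3, CH2Cl2, 0 °C
Reagents that add atoms: none
Why: Buffered Dess–Martin oxidation gives the α-chloro aldehyde under neutral, non-enolising conditions that preserve C18 (the descriptor changes only through priorities).

Step 9
Reactants: 12 (2S,3S,4E)-3-(TBS-oxy)-2-chlorohept-4-enal
Product: 14 (2R)-2-[(1R,2S,3E)-2-(TBS-oxy)-1-chlorohex-3-en-1-yl]oxirane, via lithium chlorohydrin alkoxide 13 (not isolated)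
Conditions: ICH2Cl, MeLi·LiBr, THF, −78 °C; then → rt
Reagents that add atoms: chloroiodomethane, ClCI
Why: Chloromethyllithium, made by iodine–lithium exchange in the presence of the aldehyde, adds through the Cornforth transition state (reinforced by the anti β-silyloxy group) to give the 17,18-anti alkoxide, which on warming closes by 3-exo-tet displacement of the primary chloride in preference to the hindered C18 chloride (carbenoid homologation of an aldehyde to a terminal epoxide), setting C17 as R.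

**Part B – C9–C14 aldehyde**

Step 10
Reactants: 15 (E)-but-2-en-1-ol
Product: 16 (2S,3S)-2,3-epoxybutan-1-ol
Conditions: Ti(OiPr)4 (cat.), L-(+)-diisopropyl tartrate (cat.), t-BuOOH, 4 Å sieves, CH2Cl2, −20 °C
Reagents that add atoms: tert-butyl hydroperoxide, CC(C)(C)OO
Why: Sharpless asymmetric epoxidation with the L-(+)-tartrate catalyst delivers oxygen to the face of the E allylic alcohol that gives the (2S,3S)-epoxy alcohol, the source of C13 and, after inversion, C12.

Step 11
Reactants: 16 (2S,3S)-2,3-epoxybutan-1-ol; 17 4-methoxybenzyl propargyl ether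
Product: 20 (2R,3S)-6-[(4-methoxybenzyl)oxy]-3-methylhex-4-yne-1,2-diol, via lithium acetylide of the propargyl ether 18 (not isolated), via diethyl(alkynyl)alane 19 (not isolated)
Conditions: 17, n-BuLi, toluene, −78 → 0 °C; Et2AlCl, 0 °C; then 16, 0 °C → rt; aq potassium sodium tartrate
Reagents that add atoms: none
Why: The alkynylalane binds the epoxy alcohol as its aluminium alkoxide and transfers the alkynyl group to C3 with inversion (organoaluminium opening of a 2,3-epoxy alcohol to a 1,2-diol), forming C11–C12 with the C12 methyl syn to O13.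

Step 12
Reactants: 20 (2R,3S)-6-[(4-methoxybenzyl)oxy]-3-methylhex-4-yne-1,2-diol
Product: 21 (2R,3R,4Z)-6-[(4-methoxybenzyl)oxy]-3-methyl-4-(tributylstannyl)hex-4-ene-1,2-diol
Conditions: [Cp*RuCl]4 (cat.), Bu3SnH, CH2Cl2, rt
Reagents that add atoms: tributyltin hydride, CCCC[SnH](CCCC)CCCC
Why: Ruthenium-catalysed trans-hydrostannation, in which hydrogen bonding of the free homopropargylic hydroxyl to the chloride ligand should steer tin to the proximal alkyne carbon C11 and the anti addition places C9 and C12 trans.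

Step 13
Reactants: 21 (2R,3R,4Z)-6-[(4-methoxybenzyl)oxy]-3-methyl-4-(tributylstannyl)hex-4-ene-1,2-diol
Product: 22 (2R,3R,4Z)-4-chloro-6-[(4-methoxybenzyl)oxy]-3-methylhex-4-ene-1,2-diol
Conditions: CuCl2, THF, rt
Reagents that add atoms: CuCl2, Cl[Cu]Cl
Why: Chlorodestannation of the alkenylstannane by CuCl2 replaces tin by chlorine with retention of geometry, giving the 10Z chloro olefin.

Step 14
Reactants: 22 (2R,3R,4Z)-4-chloro-6-[(4-methoxybenzyl)oxy]-3-methylhex-4-ene-1,2-diol
Product: 23 (2R,3R,4Z)-1,2-bis(TBS-oxy)-4-chloro-6-[(4-methoxybenzyl)oxy]-3-methylhex-4-ene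
Conditions: TBSOTf, 2,6-lutidine, CH2Cl2, 0 °C
Reagents that add atoms: tert-butyldimethylsilyl triflate, CC(C)(C)[Si](C)(C)OS(=O)(=O)C(F)(F)F
Why: Exhaustive silylation of the diol with silyl triflate is routine and leaves the vinyl chloride and PMB ether untouched.

Step 15
Reactants: 23 (2R,3R,4Z)-1,2-bis(TBS-oxy)-4-chloro-6-[(4-methoxybenzyl)oxy]-3-methylhex-4-ene
Product: 24 (2R,3R,4Z)-2-(TBS-oxy)-4-chloro-6-[(4-methoxybenzyl)oxy]-3-methylhex-4-en-1-ol
Conditions: HF·pyridine, pyridine, THF, 0 °C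
Reagents that add atoms: none
Why: Buffered HF·pyridine cleaves the unhindered primary TBS ether well before the secondary one (selective desilylation).

Step 16
Reactants: 24 (2R,3R,4Z)-2-(TBS-oxy)-4-chloro-6-[(4-methoxybenzyl)oxy]-3-methylhex-4-en-1-ol
Product: 25 (2R,3R,4Z)-2-(TBS-oxy)-4-chloro-6-[(4-methoxybenzyl)oxy]-3-methylhex-4-enal
Conditions: Dess–Martin periodinane, NaHCO3, CH2Cl2, 0 °C → rt
Reagents that add atoms: none
Why: Buffered Dess–Martin oxidation gives the α-silyloxy aldehyde without epimerising C13; it is used directly.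

**Part C – ring phosphonate and C5–C8 phosphonate**

Step 17
Reactants: 26 (−)-shikimic acid
Product: 28 methyl (3R,4S,5R)-5-hydroxy-3,4-(isopropylidenedioxy)cyclohex-1-ene-1-carboxylate, via methyl shikimate 27 (not isolated)
Conditions: MeOH, CSA, reflux; evaporate; Me2C(OMe)2, acetone, rt
Reagents that add atoms: methanol, CO; 2,2-dimethoxypropane, COC(C)(C)OC
Why: Fischer esterification followed by acid-catalysed acetalisation, which engages only the cis 3′,4′-diol in a five-membered acetonide and leaves the trans C5′ hydroxyl free.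

Step 18
Reactants: 28 methyl (3R,4S,5R)-5-hydroxy-3,4-(isopropylidenedioxy)cyclohex-1-ene-1-carboxylate
Product: 29 methyl (3R,4S,5R)-5-[(imidazol-1-ylcarbonothioyl)oxy]-3,4-(isopropylidenedioxy)cyclohex-1-ene-1-carboxylate
Conditions: 1,1′-thiocarbonyldiimidazole, DMAP (cat.), ClCH2CH2Cl, 60 °C
Reagents that add atoms: 1,1′-thiocarbonyldiimidazole, S=C(n1ccnc1)n1ccnc1
Why: Acylation of the remaining secondary alcohol by thiocarbonyldiimidazole gives the thiocarbonyl derivative needed for radical deoxygenation.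

Step 19
Reactants: 29 methyl (3R,4S,5R)-5-[(imidazol-1-ylcarbonothioyl)oxy]-3,4-(isopropylidenedioxy)cyclohex-1-ene-1-carboxylate
Product: 30 methyl (3R,4S)-3,4-(isopropylidenedioxy)cyclohex-1-ene-1-carboxylate
Conditions: Bu3SnH, AIBN (cat.), toluene, 100 °C
Reagents that add atoms: none
Why: Barton–McCombie deoxygenation, in which the stannyl radical adds to the thiocarbonyl group and the secondary C5′ radical fragments off and takes hydrogen from the tin hydride.

Step 20
Reactants: 30 methyl (3R,4S)-3,4-(isopropylidenedioxy)cyclohex-1-ene-1-carboxylate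
Product: 31 methyl (3R,4S)-3,4-dihydroxycyclohex-1-ene-1-carboxylate
Conditions: AcOH/H2O (4:1), 40 °C
Reagents that add atoms: none
Why: Mild aqueous acid hydrolyses the acetonide and returns the cis diol whose hydroxyls are needed to direct the hydrogenation.

Step 21
Reactants: 31 methyl (3R,4S)-3,4-dihydroxycyclohex-1-ene-1-carboxylate
Product: 32 methyl (1S,3R,4S)-3,4-dihydroxycyclohexane-1-carboxylate
Conditions: H2 (1 atm), [Ir(cod)(PCy3)(py)]PF6 (cat.), CH2Cl2, rt
Reagents that add atoms: none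
Why: Hydroxyl-directed hydrogenation, in which the cationic iridium catalyst binds the allylic C3′ hydroxyl (and its cis neighbour) and delivers H2 to that face of the trisubstituted enoate, so the ester ends trans to both oxygens and C1′ is set as S.

Step 22
Reactants: 32 methyl (1S,3R,4S)-3,4-dihydroxycyclohexane-1-carboxylate
Product: 34 allyl (1S,3R,4S)-3,4-dihydroxycyclohexane-1-carboxylate, via lithium carboxylate 33 (not isolated)
Conditions: LiOH, THF/H2O, 0 °C; evaporate; allyl bromide, DMF, rt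
Reagents that add atoms: lithium hydroxide, [Li+].[OH-]; allyl bromide, C=CCBr
Why: Saponification at 0 °C (faster than enolisation at C1′) followed by SN2 alkylation of the carboxylate exchanges the methyl for an allyl ester, which can be removed at the end under neutral conditions.

Step 23
Reactants: 34 allyl (1S,3R,4S)-3,4-dihydroxycyclohexane-1-carboxylate
Product: 35 allyl (1S,3R,4S)-4-(TBS-oxy)-3-hydroxycyclohexane-1-carboxylate
Conditions: TBSCl, imidazole, DMF, 0 °C
Reagents that add atoms: tert-butylchlorodimethylsilane, CC(C)(C)[Si](C)(C)Cl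
Why: With the ester equatorial the C4′ hydroxyl is equatorial and the C3′ hydroxyl axial, so the bulky chlorosilane should silylate O4′ selectively (regioselective monosilylation of a cis-cyclohexane-1,2-diol) and leave O3′ for acylation.

Step 24
Reactants: 36 triethyl 4-phosphonocrotonate
Product: 37 (E)-4-(diethoxyphosphoryl)but-2-enoic acid
Conditions: LiOH (1 equiv), THF/H2O, 0 °C; then aq HCl to pH 2
Reagents that add atoms: lithium hydroxide, [Li+].[OH-]
Why: One equivalent of hydroxide at 0 °C saponifies the carboxylic ester while the far less electrophilic phosphonate diethyl ester survives.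

Step 25
Reactants: 35 allyl (1S,3R,4S)-4-(TBS-oxy)-3-hydroxycyclohexane-1-carboxylate; 37 (E)-4-(diethoxyphosphoryl)but-2-enoic acid
Product: 38 allyl (1S,3R,4S)-4-(TBS-oxy)-3-{[(E)-4-(diethoxyphosphoryl)but-2-enoyl]oxy}cyclohexane-1-carboxylate
Conditions: DCC, DMAP (cat.), CH2Cl2, 0 °C → rt
Reagents that add atoms: none
Why: Steglich esterification acylates the axial C3′ hydroxyl with the phosphono acid under conditions known to keep 4-phosphonocrotonates E-configured.

Step 26
Reactants: 39 ethyl (E)-4-bromo-2-methylbut-2-enoate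
Product: 40 ethyl (E)-4-(diethoxyphosphoryl)-2-methylbut-2-enoate
Conditions: P(OEt)3, neat, 130 °C
Reagents that add atoms: triethyl phosphite, CCOP(OCC)OCC
Why: Michaelis–Arbuzov reaction of the allylic bromide gives the phosphonate, the E geometry of the conjugated ester being the thermodynamic one.

**Part D – coupling and completion**

Step 27
Reactants: 41 2-(TBS)-1,3-dithiane; 14 (2R)-2-[(1R,2S,3E)-2-(TBS-oxy)-1-chlorohex-3-en-1-yl]oxirane; 25 (2R,3R,4Z)-2-(TBS-oxy)-4-chloro-6-[(4-methoxybenzyl)oxy]-3-methylhex-4-enal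
Product: 45 C9–C23 dithiane adduct (10Z,12R,13R,14R,17R,18R,19S,20E), via lithiated silyl dithiane 42 (not isolated), via C17 lithium alkoxide 43 (not isolated), via C15 lithio dithiane 44 (not isolated)
Conditions: 41, t-BuLi, Et2O, −78 → −45 °C; 14, Et2O, −78 → −25 °C; HMPA–THF, −78 °C; then 25, THF, −78 °C; aq NH4Cl at −78 °C
Reagents that add atoms: none
Why: Lithiated 41 opens the terminal epoxide at C16 to give alkoxide 43, which is inert in ether until HMPA triggers a 1,4-Brook shift of silicon from C15 to O17, and the carbanion 44 so released adds to aldehyde 25, so that C15–C16 and then C14–C15 are formed in one flask. The closest known reaction type is the three-component anion relay coupling of 2-silyl-1,3-dithianes with an epoxide and a second electrophile, here with an aldehyde in the second role. No ring is closed; the chain is joined at C15. C14 is the only new stereocentre and should be set by polar Felkin–Anh addition to the α-silyloxy aldehyde, chelation being excluded by the bulky silyl ether and the HMPA-solvated lithium, which places O14 anti to O13 (C17 is carried from the epoxide). The step needs attack at C16 and not C17 (secured by the unhindered epoxide terminus), silyl transfer before the C17 alkoxide can displace the neighbouring C18 chloride (secured by keeping 43 cold in ether and capping it as its silyl ether as soon as HMPA is added), and carbonyl addition instead of enolisation (secured by the soft dithianyl anion at −78 °C).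

Step 28
Reactants: 45 C9–C23 dithiane adduct
Product: 46 C9–C23 α-hydroxy ketone (C15 ketone; 12R,13R,14R,17R,18R,19S)
Conditions: Hg(ClO4)2, CaCO3, THF/H2O (5:1), 0 °C
Reagents that add atoms: water, O
Why: Thiophilic Hg(ClO4)2 buffered by CaCO3 hydrolyses the hindered dithiane within minutes (metal-assisted dithioacetal hydrolysis), too quickly for oxymercuration of the disubstituted olefin or loss of the silyl and PMB ethers.

Step 29
Reactants: 46 C9–C23 α-hydroxy ketone
Product: 47 C9–C23 14,15-diol (12R,13R,14S,15S,17R,18R,19S)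
Conditions: Zn(BH4)2, Et2O, −30 °C
Reagents that add atoms: none
Why: Chelation-controlled reduction, in which zinc bridges the free C14 hydroxyl and the C15 carbonyl and hydride enters from the face away from the C13 branch, should give the 14,15-anti diol (15S, hence 15,17-syn), the silyl ethers at C13 and C17 being too poorly donating to compete for the metal.

Step 30
Reactants: 47 C9–C23 14,15-diol
Product: 48 C9–C23 bis-TES ether (14,15-bis-O-TES; 13,17,19-tris-O-TBS; 9-O-PMB)
Conditions: Et3SiOTf, 2,6-lutidine, CH2Cl2, −78 → 0 °C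
Reagents that add atoms: triethylsilyl triflate, CC[Si](CC)(CC)OS(=O)(=O)C(F)(F)F
Why: Silyl triflate caps both hindered secondary hydroxyls so that the later oxidations and base-mediated olefinations meet no free alcohol and a single fluoride treatment can clear all silyl groups at the end.

Step 31
Reactants: 48 C9–C23 bis-TES ether
Product: 49 C9–C23 allylic alcohol (C9–OH)
Conditions: DDQ, CH2Cl2/pH 7 buffer, 0 °C
Reagents that add atoms: none
Why: Oxidative cleavage of the PMB ether by DDQ (hydride abstraction from the electron-rich benzylic position, then hydrolysis) frees only the C9 alcohol, silyl ethers, the isolated olefin and the vinyl chloride being inert.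

Step 32
Reactants: 49 C9–C23 allylic alcohol
Product: 50 C9–C23 (10Z)-11-chloro enal (C9 aldehyde)
Conditions: MnO2, CH2Cl2, rt
Reagents that add atoms: none
Why: MnO2 oxidises the allylic alcohol, the only free hydroxyl, to the enal under neutral conditions that leave the 10Z geometry alone.

Step 33
Reactants: 50 C9–C23 enal; 40 ethyl (E)-4-(diethoxyphosphoryl)-2-methylbut-2-enoate
Product: 52 C5–C23 ethyl (6E,8E,10Z)-trienoate, via lithiated phosphonate 51 (not isolated)
Conditions: 40, LiN(SiMe3)2, THF, −78 °C; then 50, −78 → 0 °C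
Reagents that add atoms: none
Why: Vinylogous Horner–Wadsworth–Emmons olefination, in which the lithiated phosphonate (kept in slight excess over the base so that no free amide can attack the β-chloro enal) adds to the aldehyde and eliminates phosphate to give the E C8=C9 bond, 6E being the thermodynamic geometry of the reagent.

Step 34
Reactants: 52 C5–C23 ethyl trienoate
Product: 53 C5–C23 trienol (C5–OH)
Conditions: i-Bu2AlH, CH2Cl2, −78 °C; aq potassium sodium tartrate
Reagents that add atoms: none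
Why: i-Bu2AlH reduces the conjugated ethyl ester, the only ester present, to the allylic alcohol by 1,2-reduction and leaves silyl ethers and both chlorides alone.

Step 35
Reactants: 53 C5–C23 trienol
Product: 54 C5–C23 trienal (C5 aldehyde)
Conditions: MnO2, CH2Cl2, rt
Reagents that add atoms: none
Why: MnO2 selectively oxidises the primary trienylic alcohol to the trienal, which is used at once.

Step 36
Reactants: 54 C5–C23 trienal; 38 ring phosphonocrotonate
Product: 56 fully protected target (allyl ester; O4′-TBS; 13,17,19-tris-O-TBS; 14,15-bis-O-TES), via lithiated ring phosphonate 55 (not isolated)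
Conditions: 38, LiN(SiMe3)2, THF, −78 °C; then 54, −78 → 0 °C
Reagents that add atoms: none
Why: Vinylogous Horner–Wadsworth–Emmons olefination with the 4-phosphonocrotonate should form C4=C5 with E selectivity and brings the ring ester, a slight deficit of base relative to phosphonate avoiding deprotonation at C1′.

Step 37
Reactants: 56 fully protected target
Product: 57 silylated carboxylic acid (free C1′ acid, all hydroxyls silylated)
Conditions: Pd(PPh3)4 (cat.), morpholine, THF, rt
Reagents that add atoms: none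
Why: Tsuji–Trost deallylation, in which zerovalent palladium ionises the allyl ester to a π-allyl complex that morpholine captures, frees the acid under neutral conditions while every hydroxyl is still silylated, so the C3′ acyl group cannot migrate.

Step 38
Reactants: 57 silylated carboxylic acid
Product: 58 target, (1S,3R,4S)-3-{[(2E,4E,6E,8E,10Z,12R,13R,14S,15S,17R,18R,19S,20E)-11,18-dichloro-13,14,15,17,19-pentahydroxy-6,12-dimethyltricosa-2,4,6,8,10,20-hexaenoyl]oxy}-4-hydroxycyclohexane-1-carboxylic acid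
Conditions: HF·pyridine, pyridine, THF, 0 °C → rt
Reagents that add atoms: none
Why: Buffered HF·pyridine should cleave the four TBS and two TES ethers (global desilylation) under mildly acidic conditions that neither isomerise the chloropentaene ester nor promote acyl migration to the C4′ hydroxyl.

**Compound list**
1 | D-serine | N[C@H](CO)C(=O)O | starting material
2 | (R)-2-chloro-3-hydroxypropanoic acid | OC(=O)[C@H](Cl)CO | intermediate
3 | methyl (R)-2-chloro-3-hydroxypropanoate | COC(=O)[C@H](Cl)CO | intermediate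
4 | methyl (R)-2-chloro-3-(triethylsilyloxy)propanoate | COC(=O)[C@H](Cl)CO[Si](CC)(CC)CC | intermediate
5 | (R)-2-chloro-3-(triethylsilyloxy)propanal | O=C[C@H](Cl)CO[Si](CC)(CC)CC | intermediate
6 | but-1-yne | CCC#C | starting material
7 | (E)-but-1-enylzirconocene chloride | CC/C=C/[Zr](Cl)(C1C=CC=C1)C1C=CC=C1 | intermediate (not isolated)
8 | (E)-but-1-enyl(methyl)zinc | CC/C=C/[Zn]C | intermediate (not isolated)
9 | (2R,3S,4E)-2-chloro-1-(triethylsilyloxy)hept-4-en-3-ol | CC/C=C/[C@H](O)[C@H](Cl)CO[Si](CC)(CC)CC | intermediate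
10 | (2R,3S,4E)-3-(TBS-oxy)-2-chloro-1-(TES-oxy)hept-4-ene | CC/C=C/[C@H](O[Si](C)(C)C(C)(C)C)[C@H](Cl)CO[Si](CC)(CC)CC | intermediate
11 | (2R,3S,4E)-3-(TBS-oxy)-2-chlorohept-4-en-1-ol | CC/C=C/[C@H](O[Si](C)(C)C(C)(C)C)[C@H](Cl)CO | intermediate
12 | (2S,3S,4E)-3-(TBS-oxy)-2-chlorohept-4-enal | CC/C=C/[C@H](O[Si](C)(C)C(C)(C)C)[C@H](Cl)C=O | intermediate
13 | lithium (2R,3R,4S,5E)-4-(TBS-oxy)-1,3-dichlorooct-5-en-2-olate | CC/C=C/[C@H](O[Si](C)(C)C(C)(C)C)[C@H](Cl)[C@H]([O-])CCl.[Li+] | intermediate (not isolated)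
14 | (2R)-2-[(1R,2S,3E)-2-(TBS-oxy)-1-chlorohex-3-en-1-yl]oxirane (C16–C23 chloro epoxide) | CC/C=C/[C@H](O[Si](C)(C)C(C)(C)C)[C@H](Cl)[C@H]1CO1 | intermediate
15 | (E)-but-2-en-1-ol | C/C=C/CO | starting material
16 | (2S,3S)-2,3-epoxybutan-1-ol | OC[C@@H]1O[C@H]1C | intermediate
17 | 4-methoxybenzyl propargyl ether | C#CCOCc1ccc(OC)cc1 | starting material
18 | lithium acetylide of 17 | [Li]C#CCOCc1ccc(OC)cc1 | intermediate (not isolated)
19 | diethyl{3-[(4-methoxybenzyl)oxy]prop-1-yn-1-yl}alane | CC[Al](CC)C#CCOCc1ccc(OC)cc1 | intermediate (not isolated)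
20 | (2R,3S)-6-[(4-methoxybenzyl)oxy]-3-methylhex-4-yne-1,2-diol | OC[C@H](O)[C@@H](C)C#CCOCc1ccc(OC)cc1 | intermediate
21 | (2R,3R,4Z)-6-[(4-methoxybenzyl)oxy]-3-methyl-4-(tributylstannyl)hex-4-ene-1,2-diol | OC[C@H](O)[C@@H](C)/C([Sn](CCCC)(CCCC)CCCC)=C/COCc1ccc(OC)cc1 | intermediate
22 | (2R,3R,4Z)-4-chloro-6-[(4-methoxybenzyl)oxy]-3-methylhex-4-ene-1,2-diol | OC[C@H](O)[C@@H](C)/C(Cl)=C/COCc1ccc(OC)cc1 | intermediate
23 | (2R,3R,4Z)-1,2-bis(TBS-oxy)-4-chloro-6-[(4-methoxybenzyl)oxy]-3-methylhex-4-ene | CC(C)(C)[Si](C)(C)OC[C@H](O[Si](C)(C)C(C)(C)C)[C@@H](C)/C(Cl)=C/COCc1ccc(OC)cc1 | intermediate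
24 | (2R,3R,4Z)-2-(TBS-oxy)-4-chloro-6-[(4-methoxybenzyl)oxy]-3-methylhex-4-en-1-ol | OC[C@H](O[Si](C)(C)C(C)(C)C)[C@@H](C)/C(Cl)=C/COCc1ccc(OC)cc1 | intermediate
25 | (2R,3R,4Z)-2-(TBS-oxy)-4-chloro-6-[(4-methoxybenzyl)oxy]-3-methylhex-4-enal (C9–C14 aldehyde) | O=C[C@H](O[Si](C)(C)C(C)(C)C)[C@@H](C)/C(Cl)=C/COCc1ccc(OC)cc1 | intermediate
26 | (−)-shikimic acid | OC(=O)C1=C[C@@H](O)[C@@H](O)[C@H](O)C1 | starting material
27 | methyl shikimate | COC(=O)C1=C[C@@H](O)[C@@H](O)[C@H](O)C1 | intermediate (not isolated)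
28 | methyl (3R,4S,5R)-5-hydroxy-3,4-(isopropylidenedioxy)cyclohex-1-ene-1-carboxylate | COC(=O)C1=C[C@H]2OC(C)(C)O[C@H]2[C@H](O)C1 | intermediate
29 | methyl (3R,4S,5R)-5-[(imidazol-1-ylcarbonothioyl)oxy]-3,4-(isopropylidenedioxy)cyclohex-1-ene-1-carboxylate | COC(=O)C1=C[C@H]2OC(C)(C)O[C@H]2[C@H](OC(=S)n3ccnc3)C1 | intermediate
30 | methyl (3R,4S)-3,4-(isopropylidenedioxy)cyclohex-1-ene-1-carboxylate | COC(=O)C1=C[C@H]2OC(C)(C)O[C@H]2CC1 | intermediate
31 | methyl (3R,4S)-3,4-dihydroxycyclohex-1-ene-1-carboxylate | COC(=O)C1=C[C@@H](O)[C@@H](O)CC1 | intermediate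
32 | methyl (1S,3R,4S)-3,4-dihydroxycyclohexane-1-carboxylate | O[C@@H]1C[C@@H](C(=O)OC)CC[C@@H]1O | intermediate
33 | lithium (1S,3R,4S)-3,4-dihydroxycyclohexane-1-carboxylate | O[C@@H]1C[C@@H](C(=O)[O-])CC[C@@H]1O.[Li+] | intermediate (not isolated)
34 | allyl (1S,3R,4S)-3,4-dihydroxycyclohexane-1-carboxylate | O[C@@H]1C[C@@H](C(=O)OCC=C)CC[C@@H]1O | intermediate
35 | allyl (1S,3R,4S)-4-(TBS-oxy)-3-hydroxycyclohexane-1-carboxylate | O[C@@H]1C[C@@H](C(=O)OCC=C)CC[C@@H]1O[Si](C)(C)C(C)(C)C | intermediate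
36 | triethyl 4-phosphonocrotonate, ethyl (E)-4-(diethoxyphosphoryl)but-2-enoate | CCOC(=O)/C=C/CP(=O)(OCC)OCC | starting material
37 | (E)-4-(diethoxyphosphoryl)but-2-enoic acid | OC(=O)/C=C/CP(=O)(OCC)OCC | intermediate
38 | allyl (1S,3R,4S)-4-(TBS-oxy)-3-{[(E)-4-(diethoxyphosphoryl)but-2-enoyl]oxy}cyclohexane-1-carboxylate (ring phosphonocrotonate) | CCOP(=O)(OCC)C/C=C/C(=O)O[C@@H]1C[C@@H](C(=O)OCC=C)CC[C@@H]1O[Si](C)(C)C(C)(C)C | intermediate
39 | ethyl (E)-4-bromo-2-methylbut-2-enoate | CCOC(=O)/C(C)=C/CBr | starting material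
40 | ethyl (E)-4-(diethoxyphosphoryl)-2-methylbut-2-enoate | CCOC(=O)/C(C)=C/CP(=O)(OCC)OCC | intermediate
41 | 2-(tert-butyldimethylsilyl)-1,3-dithiane | CC(C)(C)[Si](C)(C)C1SCCCS1 | starting material
42 | 2-lithio-2-(tert-butyldimethylsilyl)-1,3-dithiane | CC(C)(C)[Si](C)(C)C1([Li])SCCCS1 | intermediate (not isolated)
43 | lithium (2R,3R,4S,5E)-4-(TBS-oxy)-3-chloro-1-[2-(TBS)-1,3-dithian-2-yl]oct-5-en-2-olate (C17 alkoxide) | CC/C=C/[C@H](O[Si](C)(C)C(C)(C)C)[C@H](Cl)[C@H]([O-])CC1([Si](C)(C)C(C)(C)C)SCCCS1.[Li+] | intermediate (not isolated)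
44 | 2-lithio-2-[(2R,3R,4S,5E)-2,4-bis(TBS-oxy)-3-chlorooct-5-en-1-yl]-1,3-dithiane (C15 carbanion) | CC/C=C/[C@H](O[Si](C)(C)C(C)(C)C)[C@H](Cl)[C@H](O[Si](C)(C)C(C)(C)C)CC1([Li])SCCCS1 | intermediate (not isolated)
45 | C9–C23 dithiane adduct: 9-O-PMB, (10Z)-11-chloro, (12R)-methyl, (13R)-OTBS, (14R)-OH, C15 as 1,3-dithiane-2,2-diyl, (17R)-OTBS, (18R)-chloro, (19S)-OTBS, (20E)-ene | CC/C=C/[C@H](O[Si](C)(C)C(C)(C)C)[C@H](Cl)[C@H](O[Si](C)(C)C(C)(C)C)CC1(SCCCS1)[C@H](O)[C@H](O[Si](C)(C)C(C)(C)C)[C@@H](C)/C(Cl)=C/COCc1ccc(OC)cc1 | intermediate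
46 | C9–C23 α-hydroxy ketone: as 45 with C15 ketone (12R,13R,14R,17R,18R,19S) | CC/C=C/[C@H](O[Si](C)(C)C(C)(C)C)[C@H](Cl)[C@H](O[Si](C)(C)C(C)(C)C)CC(=O)[C@H](O)[C@H](O[Si](C)(C)C(C)(C)C)[C@@H](C)/C(Cl)=C/COCc1ccc(OC)cc1 | intermediate
47 | C9–C23 14,15-diol (10Z,12R,13R,14S,15S,17R,18R,19S,20E): 9-O-PMB, 13,17,19-tris-O-TBS | CC/C=C/[C@H](O[Si](C)(C)C(C)(C)C)[C@H](Cl)[C@H](O[Si](C)(C)C(C)(C)C)C[C@H](O)[C@H](O)[C@H](O[Si](C)(C)C(C)(C)C)[C@@H](C)/C(Cl)=C/COCc1ccc(OC)cc1 | intermediate
48 | C9–C23 bis-TES ether: 14,15-bis-O-TES, 13,17,19-tris-O-TBS, 9-O-PMB | CC/C=C/[C@H](O[Si](C)(C)C(C)(C)C)[C@H](Cl)[C@H](O[Si](C)(C)C(C)(C)C)C[C@H](O[Si](CC)(CC)CC)[C@H](O[Si](CC)(CC)CC)[C@H](O[Si](C)(C)C(C)(C)C)[C@@H](C)/C(Cl)=C/COCc1ccc(OC)cc1 | intermediate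
49 | C9–C23 allylic alcohol: as 48 with free C9–OH | CC/C=C/[C@H](O[Si](C)(C)C(C)(C)C)[C@H](Cl)[C@H](O[Si](C)(C)C(C)(C)C)C[C@H](O[Si](CC)(CC)CC)[C@H](O[Si](CC)(CC)CC)[C@H](O[Si](C)(C)C(C)(C)C)[C@@H](C)/C(Cl)=C/CO | intermediate
50 | C9–C23 (10Z)-11-chloro enal: as 49 with C9 aldehyde | CC/C=C/[C@H](O[Si](C)(C)C(C)(C)C)[C@H](Cl)[C@H](O[Si](C)(C)C(C)(C)C)C[C@H](O[Si](CC)(CC)CC)[C@H](O[Si](CC)(CC)CC)[C@H](O[Si](C)(C)C(C)(C)C)[C@@H](C)/C(Cl)=C/C=O | intermediate
51 | lithium salt of the C8 carbanion of 40 | CCOC(=O)/C(C)=C/[CH-]P(=O)(OCC)OCC.[Li+] | intermediate (not isolated)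
52 | C5–C23 ethyl (6E,8E,10Z)-trienoate (silyl ethers as in 48) | CC/C=C/[C@H](O[Si](C)(C)C(C)(C)C)[C@H](Cl)[C@H](O[Si](C)(C)C(C)(C)C)C[C@H](O[Si](CC)(CC)CC)[C@H](O[Si](CC)(CC)CC)[C@H](O[Si](C)(C)C(C)(C)C)[C@@H](C)/C(Cl)=C/C=C/C=C(C)/C(=O)OCC | intermediate
53 | C5–C23 trienol (C5–OH) | CC/C=C/[C@H](O[Si](C)(C)C(C)(C)C)[C@H](Cl)[C@H](O[Si](C)(C)C(C)(C)C)C[C@H](O[Si](CC)(CC)CC)[C@H](O[Si](CC)(CC)CC)[C@H](O[Si](C)(C)C(C)(C)C)[C@@H](C)/C(Cl)=C/C=C/C=C(C)/CO | intermediate
54 | C5–C23 trienal (C5 aldehyde) | CC/C=C/[C@H](O[Si](C)(C)C(C)(C)C)[C@H](Cl)[C@H](O[Si](C)(C)C(C)(C)C)C[C@H](O[Si](CC)(CC)CC)[C@H](O[Si](CC)(CC)CC)[C@H](O[Si](C)(C)C(C)(C)C)[C@@H](C)/C(Cl)=C/C=C/C=C(C)/C=O | intermediate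
55 | lithium salt of the C4 carbanion of 38 | CCOP(=O)(OCC)[CH-]/C=C/C(=O)O[C@@H]1C[C@@H](C(=O)OCC=C)CC[C@@H]1O[Si](C)(C)C(C)(C)C.[Li+] | intermediate (not isolated)
56 | fully protected target: allyl ester, O4′-TBS, 13,17,19-tris-O-TBS, 14,15-bis-O-TES | CC/C=C/[C@H](O[Si](C)(C)C(C)(C)C)[C@H](Cl)[C@H](O[Si](C)(C)C(C)(C)C)C[C@H](O[Si](CC)(CC)CC)[C@H](O[Si](CC)(CC)CC)[C@H](O[Si](C)(C)C(C)(C)C)[C@@H](C)/C(Cl)=C/C=C/C=C(C)/C=C/C=C/C(=O)O[C@@H]1C[C@@H](C(=O)OCC=C)CC[C@@H]1O[Si](C)(C)C(C)(C)C | intermediate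
57 | silylated carboxylic acid: as 56 with free C1′ acid | CC/C=C/[C@H](O[Si](C)(C)C(C)(C)C)[C@H](Cl)[C@H](O[Si](C)(C)C(C)(C)C)C[C@H](O[Si](CC)(CC)CC)[C@H](O[Si](CC)(CC)CC)[C@H](O[Si](C)(C)C(C)(C)C)[C@@H](C)/C(Cl)=C/C=C/C=C(C)/C=C/C=C/C(=O)O[C@@H]1C[C@@H](C(=O)O)CC[C@@H]1O[Si](C)(C)C(C)(C)C | intermediate
58 | (1S,3R,4S)-3-{[(2E,4E,6E,8E,10Z,12R,13R,14S,15S,17R,18R,19S,20E)-11,18-dichloro-13,14,15,17,19-pentahydroxy-6,12-dimethyltricosa-2,4,6,8,10,20-hexaenoyl]oxy}-4-hydroxycyclohexane-1-carboxylic acid | CC/C=C/[C@H](O)[C@H](Cl)[C@H](O)C[C@H](O)[C@H](O)[C@H](O)[C@@H](C)/C(Cl)=C/C=C/C=C(C)/C=C/C=C/C(=O)O[C@@H]1C[C@@H](C(=O)O)CC[C@@H]1O | target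

**Step count and risks**
Total: 38 steps. Longest linear sequence: 21 steps (steps 1–9, then 27–38, from D-serine).

Steps most likely to fail:

1. Step 27. The silyl shift may lag, so that the C17 alkoxide displaces the C18 chloride; the relay carbanion may be quenched by proton transfer from the α-branched aldehyde; or facial selectivity at C14 may erode. The fallback runs the coupling stepwise from 14 and rejoins the route at 45. 2-Lithio-1,3-dithiane (from 1,3-dithiane and n-BuLi, THF, −30 °C) opens 14 at C16 and a cold quench gives the C17 hydroxy dithiane F1. TBSOTf and 2,6-lutidine convert it into the bis-silyl ether dithiane F2. Metalation of F2 with t-BuLi in THF–HMPA at −78 °C regenerates carbanion 44, which is treated with aldehyde 25 to give 45.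

2. Step 12. Tin may be delivered to the distal carbon C10, because the directing hydroxyl is one carbon further from the alkyne than in the best precedents, or the stannane may protodestannylate. The fallback sets out from 20 and returns at 23. Both hydroxyls are silylated (TBSOTf, 2,6-lutidine) to give the bis-silyl ether alkyne F3, and DDQ frees the propargylic alcohol F4. NaAlH2(OCH2CH2OMe)2 in THF then effects hydroxyl-directed trans-hydroalumination with aluminium on C11, and an N-chlorosuccinimide quench gives the (Z)-chloro allylic alcohol F5. 4-Methoxybenzyl trichloroacetimidate with catalytic La(OTf)3 re-protects C9 to give 23.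

3. Step 5. The α-chloro aldehyde may enolise (eroding C18) or eliminate the β-silyloxy group while the slow zinc reagent adds, and the facial selectivity of the zinc reagent may be modest. The fallback sets out from 5 and returns at 9. Lithium but-1-ynide (from 6 and n-BuLi, THF, −78 °C), a small and fast nucleophile, is expected to add with Cornforth anti selectivity to give the propargylic chlorohydrin F6. Trans-hydrostannation with [Cp*RuCl]4 and Bu3SnH, directed by the propargylic hydroxyl, gives the alkenylstannane F7. Protodestannation with copper thiophene-2-carboxylate, CuO2C(C4H3S), in DMF leaves the E olefin of 9.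

Further compounds
F1 | step 27 | 2-[(2R,3R,4S,5E)-4-(TBS-oxy)-3-chloro-2-hydroxyoct-5-en-1-yl]-1,3-dithiane | CC/C=C/[C@H](O[Si](C)(C)C(C)(C)C)[C@H](Cl)[C@H](O)CC1SCCCS1
F2 | step 27 | 2-[(2R,3R,4S,5E)-2,4-bis(TBS-oxy)-3-chlorooct-5-en-1-yl]-1,3-dithiane | CC/C=C/[C@H](O[Si](C)(C)C(C)(C)C)[C@H](Cl)[C@H](O[Si](C)(C)C(C)(C)C)CC1SCCCS1
F3 | step 12 | (2R,3S)-1,2-bis(TBS-oxy)-6-[(4-methoxybenzyl)oxy]-3-methylhex-4-yne | CC(C)(C)[Si](C)(C)OC[C@H](O[Si](C)(C)C(C)(C)C)[C@@H](C)C#CCOCc1ccc(OC)cc1
F4 | step 12 | (4S,5R)-5,6-bis(TBS-oxy)-4-methylhex-2-yn-1-ol | CC(C)(C)[Si](C)(C)OC[C@H](O[Si](C)(C)C(C)(C)C)[C@@H](C)C#CCO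
F5 | step 12 | (2Z,4R,5R)-5,6-bis(TBS-oxy)-3-chloro-4-methylhex-2-en-1-ol | CC(C)(C)[Si](C)(C)OC[C@H](O[Si](C)(C)C(C)(C)C)[C@@H](C)/C(Cl)=C/CO
F6 | step 5 | (2R,3S)-2-chloro-1-(triethylsilyloxy)hept-4-yn-3-ol | CCC#C[C@H](O)[C@H](Cl)CO[Si](CC)(CC)CC
F7 | step 5 | (2R,3R,4Z)-2-chloro-4-(tributylstannyl)-1-(triethylsilyloxy)hept-4-en-3-ol | CC/C=C([Sn](CCCC)(CCCC)CCCC)/[C@H](O)[C@H](Cl)CO[Si](CC)(CC)CC
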